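An equilibrium cannot be what stops these runs, since going from 0.065 mM to 0.26 mM of precatalyst raises the mean plateau from 82.2% to 88.0%, and a catalyst does not move an equilibrium.

the same everywhere: starting material 0.067 M

|  | coupling partner | protic impurity | precatalyst | remark | time |
|---|---|---|---|---|---|
| south | 0.067 M | 0.0134 M | 0.065 mM | run made earlier |  |
| south-east | 0.067 M | 0.0134 M | 0.26 mM | run made earlier |  |
| north-east | 0.067 M | 0.027 M | 0.13 mM | run made earlier |  |
| flask | 0.0670 M | 0.0134 M | 0.13 mM |  | 1.5 h |

| run | time / min | product / % |
|---|---|---|
| south | 20.0 | 82 |
| south | 40.0 | 81 |
| south | 50.0 | 83 |
| south | 80.0 | 83 |
| south-east | 20.0 | 87 |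
| south-east | 40.0 | 87 |
| south-east | 50.0 | 89 |
| south-east | 80.0 | 89 |
| north-east | 10.0 | 71 |
| north-east | 25.0 | 72 |
| north-east | 50.0 | 72 |
| north-east | 80.0 | 67 |

(each reading ± 2 percentage points)

- which holds at 1.5 h: what has brought the reaction to rest, or that it has not come to rest (no working catalyst is left / the coupling partner has run out first / it is still moving / forward and back rates have come level / all of the starting material has reacted)
- product at 1.5 h, in percent of the starting material charged

- the reaction counts as stopped when no species that holds the starting material changes by six tenths of a point or more over the second half of the time

So I read each plateau as a race that is over by the first reading: the catalyst turns starting material into product while protic impurity quenches it one for one. If both uses are first order in starting material, their ratio is M/[protic impurity], where M, my match concentration, is the [protic impurity] at which both run equally fast at a given catalyst charge, a selectivity factor in concentration form. Integrating gives M as the product made divided by the logarithm of charged over surviving [protic impurity].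

The north-east run has the flask's precatalyst, and its mean of 70.5% gives 35.9 mM. Solving the same relation for the flask, I find 10.6 mM quenched, so 84.2% product. With equal charges the readings cannot name the victim, but I wager on the starting material, which then runs out.

The forecast, from “the impurity competitively destroying the coupling partner”, says the coupling partner has run out first and 85%, so we part on the end and differ little on the number.

The flask gives: all of the starting material has reacted, with 83.6% product.

    starting material + protic impurity → quenched substrate (k = 2.40 M⁻¹ s⁻¹)
    coupling partner + catalyst intermediate B ⇌ catalyst intermediate C (K = 42.0 M⁻¹, k = 1700 M⁻¹ s⁻¹)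
    catalyst intermediate A → spent catalyst (k = 0.0410 s⁻¹)
    precatalyst → free catalyst (k = 0.600 s⁻¹)
    starting material + free catalyst → catalyst intermediate A (k = 1600 M⁻¹ s⁻¹)
    catalyst intermediate C → free catalyst + product (k = 930 s⁻¹)
    catalyst intermediate A ⇌ catalyst intermediate B (K = 25.0, k = 140 s⁻¹)

At 0.1568 min in this flask, the catalyst takes starting material 8.1 times as fast as the quench, whose half-life is then 1.1 min. Nearly all of the conversion stands after 0.463 min, sooner than that half-life, and at the asked time starting material is 0% and quenched substrate 16.4%, against my 15.8%. Carried to the neighbour with 0.0034 M of protic impurity, M gives 95.8% product, and that flask stands at 95.5%.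

Readings and results were generated by integration with made-up constants, noise included.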